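**Remark (assumption):** Atoms are numbered as in labdanes (ring A = C1–C5, C10; ring B = C5–C10; C17 = ester carbon on C8; side chain C11–C16). The facial sense of the copper–bis(oxazoline) catalyst on the new chelate in step 8 is assumed by analogy with N-enoyl imides; the ligand antipode would be used if the opposite sense were found.

## Retrosynthetic overview

1. The target is traced back to the cis-fused pyrazolidinone 15: methanolysis turns the lactam C=O into the C17 methyl ester, and an allylic diazene rearrangement turns C7–N/Δ5 into C5–H/Δ6 with loss of N2.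
2. 15 comes from the hydrazide-tethered triene 14 by an intramolecular Diels–Alder reaction that forms C7–C8 and C9–C10 (ring B) and sets C7, C8, C9 and C10.
3. 14 comes from N-acylation of the 1-hydrazinodiene 6 (β-cyclocitral; Takai, Cu N-vinylation, tosylation) with the enoyl chloride 13, made by cross-metathesis of 11 (iodoenoate 9 + butenylzinc).
4. Enabling feature: ring B is a cyclohex-2-ene-1-carboxylate. C6=C7 is allylic to C5–H, and C8 carries the carbonyl C17 next to C7, so an N–N unit can bridge C7 and C17; the C7–N bond then relays its configuration to C5 and leaves as N2.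
5. Ring order: ring A is bought (β-cyclocitral); ring B and the temporary pyrazolidinone form together in step 8; the pyrazolidinone is opened in step 9 and its N–N unit expelled in step 10.

Key step: step 8

## Route

Step 1
Reactants: 1 β-cyclocitral (2,6,6-trimethylcyclohex-1-ene-1-carbaldehyde); 2 iodoform
Product: 3 (E)-2-(2-iodoethenyl)-1,3,3-trimethylcyclohex-1-ene
Conditions: CrCl2 (6 equiv), THF, 0 → 23 °C, dark
Reagents that add atoms: none
Why: Takai olefination; the gem-dichromium species from CHI3/CrCl2 adds to the aldehyde and eliminates to the (E)-iodoalkene, which fixes the outside position of the later nitrogen on the diene.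

Step 2
Reactants: 3 dienyl iodide; 4 tert-butyl carbazate
Product: 5 tert-butyl 1-[(E)-2-(2,6,6-trimethylcyclohex-1-en-1-yl)ethenyl]hydrazine-1-carboxylate
Conditions: CuI (10 mol%), 1,10-phenanthroline (20 mol%), Cs2CO3, DMF, 80 °C
Reagents that add atoms: none
Why: Copper-catalysed Goldberg-type N-alkenylation of a hydrazide; the Boc-bearing N–H forms the copper amidate, so coupling should occur at that nitrogen with retention of the E geometry.

Step 3
Reactants: 5 N-amino ene-carbamate
Product: 6 tert-butyl 2-tosyl-1-[(E)-2-(2,6,6-trimethylcyclohex-1-en-1-yl)ethenyl]hydrazine-1-carboxylate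
Conditions: TsCl (1.05 equiv), pyridine, CH2Cl2, 0 °C
Reagents that add atoms: 4-methylbenzenesulfonyl chloride, Cc1ccc(cc1)S(Cl)(=O)=O
Why: N-sulfonylation of the only nucleophilic nitrogen (the terminal NH2); the sulfonyl group later activates the tether acyl group and serves as the nucleofuge that generates the diazene.

Step 4
Reactants: 7 methyl 4-hydroxybut-2-ynoate
Product: 8 methyl 4-acetoxybut-2-ynoate
Conditions: Ac2O, pyridine, DMAP (cat.), CH2Cl2, 0 → 23 °C
Reagents that add atoms: acetic anhydride, CC(=O)OC(C)=O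
Why: DMAP-catalysed O-acetylation installs the C16 acetate of the target at the outset.

Step 5
Reactants: 8 acetoxy ynoate
Product: 9 methyl (2Z)-4-acetoxy-3-iodobut-2-enoate
Conditions: NaI (1.5 equiv), AcOH, 70 °C
Reagents that add atoms: sodium iodide, [Na+].[I-]
Why: Conjugate hydroiodination of an ynoate; anti addition of HI places iodine cis to the ester, which sets the C13=C14 geometry of the target.

Step 6
Reactants: 9 iodoenoate; 10 but-3-en-1-ylzinc bromide
Product: 11 methyl (2E)-3-(acetoxymethyl)hepta-2,6-dienoate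
Conditions: Pd(PPh3)4 (3 mol%), THF, 0 → 23 °C
Reagents that add atoms: none
Why: Negishi coupling forms C12–C13 with retention of alkene geometry (chain cis to the ester); oxidative addition into the β-iodoenoate is faster than ionisation of the allylic acetate.

Step 7
Reactants: 11 dienoate; 12 acryloyl chloride; 6 N′-tosyl hydrazinodiene
Product: 14 tert-butyl 2-[(2E,6E)-6-(acetoxymethyl)-8-methoxy-8-oxoocta-2,6-dienoyl]-2-tosyl-1-[(E)-2-(2,6,6-trimethylcyclohex-1-en-1-yl)ethenyl]hydrazine-1-carboxylate, via acid chloride 13 (not isolated)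
Conditions: 11, 12 (3 equiv), Hoveyda–Grubbs II (3 mol%), CH2Cl2, 40 °C; evaporate excess 12; then 6, NaH (1.05 equiv), THF, −78 → 0 °C
Reagents that add atoms: none
Why: Cross-metathesis of the terminal alkene with acryloyl chloride gives the (E)-enoyl chloride (the trisubstituted enoate is inert), and the sodium sulfonamide of 6 is N-acylated without an amine base, which avoids vinylketene formation.

Step 8
Reactants: 14 hydrazide-tethered triene
Product: 15 tert-butyl (3aR,4R,4aS,9aS)-4-[(3E)-3-(acetoxymethyl)-5-methoxy-5-oxopent-3-en-1-yl]-4a,8,8-trimethyl-3-oxo-2-tosyl-2,3,3a,4,4a,5,6,7,8,9a-decahydro-1H-benzo[f]indazole-1-carboxylate (cis-fused pyrazolidinone on C7–C8; Δ5; labdane 7S,8R,9R,10S)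
Conditions: [Cu((R,R)-t-Bu-box)](SbF6)2 (10 mol%), 4 Å MS, CH2Cl2, −20 → 0 °C
Reagents that add atoms: none
Why: Proposed new method: two-point binding of the N-acyl sulfonamide (C17=O and one S=O, a six-membered chelate as in Lewis-acid complexes of N-enoyl sultams) to cationic Cu(II)–box should lower the LUMO of the C8=C9 enoyl unit and hold N1 syn to C8, so the carbamate-substituted 1-aminodiene C7=C6–C5=C10 adds in a concerted, asynchronous [4+2]; the closest known reaction types are the Cu(II)–bis(oxazoline)-catalysed intramolecular Diels–Alder of trienimides and the Diels–Alder/allylic diazene sequence of 1-hydrazinodienes, the hydrazide-tethered intramolecular form being new. Ring B closes as the six-membered [4+2] ring and the pyrazolidinone as the five-membered tether ring of a type-1 (1,3,8-nonatriene-like) intramolecular Diels–Alder, which enforces the C7–C8/C9–C10 regiochemistry that a β-alkyl enoate would not give reliably in an intermolecular reaction at the hindered C10 terminus. C8/C9 trans follows from the (E)-enoyl geometry; C7–N anti to C10–CH3 follows from suprafacial addition to the (E)-diene (CH3 inside, N1 outside); the C9 chain syn to C10–CH3 follows from the tether-carbonyl-endo (cis-fused) transition state. That endo mode is the selectivity the step needs, and it should be secured by the C4 gem-dimethyl group, which blocks the quadrant under C5 for an endo C9 chain, together with the chelated carbonyl. The absolute configuration (C10, with the others tied to it) is set by the ligand shielding one face of the chelated enoyl unit, and the low temperature suppresses the uncatalysed background reaction and the [1,5]-H shift of the cis-methyl diene.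

Step 9
Reactants: 15 pyrazolidinone cycloadduct
Product: 16 methyl (1R,2R,3S,8aS)-1-[(3E)-3-(acetoxymethyl)-5-methoxy-5-oxopent-3-en-1-yl]-3-[1-(tert-butoxycarbonyl)-2-tosylhydrazin-1-yl]-5,5,8a-trimethyl-1,2,3,5,6,7,8,8a-octahydronaphthalene-2-carboxylate
Conditions: NaOMe (1.05 equiv), THF–MeOH 4:1, −40 °C; then AcOH
Reagents that add atoms: sodium methoxide, C[O-].[Na+]
Why: Alkoxide ring-opening of an N-sulfonyl lactam at C17; the sulfonamide anion formed is non-basic, so the single equivalent of methoxide is consumed and the acetate and the C8 centre should survive.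

Step 10
Reactants: 16 ring-opened N-Boc-N′-tosyl hydrazide
Product: 19 methyl (2E)-3-(acetoxymethyl)-5-[(1R,2S,4aR,8aS)-2-(methoxycarbonyl)-5,5,8a-trimethyl-1,2,4a,5,6,7,8,8a-octahydronaphthalen-1-yl]pent-2-enoate (CNP0190145.1), via N-allyl-N′-tosylhydrazine 17 (not isolated), via allylic diazene 18 (not isolated)
Conditions: TFA–CH2Cl2 1:4, 0 °C; evaporate; NaOAc·3H2O (5 equiv), CHCl3, 55 °C
Reagents that add atoms: none
Why: Boc acidolysis, then acetate-promoted loss of sulfinate from the N-allyl-N′-tosylhydrazine gives the monoalkyl diazene, which undergoes the allylic diazene rearrangement (retro-ene); hydrogen is delivered suprafacially from nitrogen to C5 on the face of the C7–N bond (anti to C10–CH3), which should give the trans ring fusion, shift the alkene to C6=C7 and release N2. The C8 descriptor changes from R to S only through CIP priorities.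

## Compound list

1 | β-cyclocitral (2,6,6-trimethylcyclohex-1-ene-1-carbaldehyde) | CC1=C(C=O)C(C)(C)CCC1 | starting material
2 | iodoform | IC(I)I | starting material
3 | (E)-2-(2-iodoethenyl)-1,3,3-trimethylcyclohex-1-ene | CC1=C(/C=C/I)C(C)(C)CCC1 | intermediate
4 | tert-butyl carbazate | CC(C)(C)OC(=O)NN | starting material
5 | tert-butyl 1-[(E)-2-(2,6,6-trimethylcyclohex-1-en-1-yl)ethenyl]hydrazine-1-carboxylate | CC1=C(/C=C/N(N)C(=O)OC(C)(C)C)C(C)(C)CCC1 | intermediate
6 | tert-butyl 2-tosyl-1-[(E)-2-(2,6,6-trimethylcyclohex-1-en-1-yl)ethenyl]hydrazine-1-carboxylate | CC1=C(/C=C/N(NS(=O)(=O)c2ccc(C)cc2)C(=O)OC(C)(C)C)C(C)(C)CCC1 | intermediate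
7 | methyl 4-hydroxybut-2-ynoate | COC(=O)C#CCO | starting material
8 | methyl 4-acetoxybut-2-ynoate | COC(=O)C#CCOC(C)=O | intermediate
9 | methyl (2Z)-4-acetoxy-3-iodobut-2-enoate | COC(=O)/C=C(\I)COC(C)=O | intermediate
10 | but-3-en-1-ylzinc bromide | C=CCC[Zn]Br | starting material
11 | methyl (2E)-3-(acetoxymethyl)hepta-2,6-dienoate | COC(=O)/C=C(\CCC=C)COC(C)=O | intermediate
12 | acryloyl chloride | C=CC(Cl)=O | starting material
13 | methyl (2E,6E)-3-(acetoxymethyl)-8-chloro-8-oxoocta-2,6-dienoate | COC(=O)/C=C(\CC/C=C/C(Cl)=O)COC(C)=O | intermediate (not isolated)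
14 | tert-butyl 2-[(2E,6E)-6-(acetoxymethyl)-8-methoxy-8-oxoocta-2,6-dienoyl]-2-tosyl-1-[(E)-2-(2,6,6-trimethylcyclohex-1-en-1-yl)ethenyl]hydrazine-1-carboxylate | COC(=O)/C=C(\CC/C=C/C(=O)N(N(/C=C/C1=C(C)CCCC1(C)C)C(=O)OC(C)(C)C)S(=O)(=O)c1ccc(C)cc1)COC(C)=O | intermediate
15 | tert-butyl (3aR,4R,4aS,9aS)-4-[(3E)-3-(acetoxymethyl)-5-methoxy-5-oxopent-3-en-1-yl]-4a,8,8-trimethyl-3-oxo-2-tosyl-2,3,3a,4,4a,5,6,7,8,9a-decahydro-1H-benzo[f]indazole-1-carboxylate | COC(=O)/C=C(\CC[C@@H]1[C@H]2C(=O)N(S(=O)(=O)c3ccc(C)cc3)N(C(=O)OC(C)(C)C)[C@H]2C=C2C(C)(C)CCC[C@@]12C)COC(C)=O | intermediate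
16 | methyl (1R,2R,3S,8aS)-1-[(3E)-3-(acetoxymethyl)-5-methoxy-5-oxopent-3-en-1-yl]-3-[1-(tert-butoxycarbonyl)-2-tosylhydrazin-1-yl]-5,5,8a-trimethyl-1,2,3,5,6,7,8,8a-octahydronaphthalene-2-carboxylate | COC(=O)/C=C(\CC[C@@H]1[C@@H](C(=O)OC)[C@@H](N(NS(=O)(=O)c2ccc(C)cc2)C(=O)OC(C)(C)C)C=C2C(C)(C)CCC[C@@]12C)COC(C)=O | intermediate
17 | methyl (1R,2R,3S,8aS)-1-[(3E)-3-(acetoxymethyl)-5-methoxy-5-oxopent-3-en-1-yl]-5,5,8a-trimethyl-3-(2-tosylhydrazin-1-yl)-1,2,3,5,6,7,8,8a-octahydronaphthalene-2-carboxylate | COC(=O)/C=C(\CC[C@@H]1[C@@H](C(=O)OC)[C@@H](NNS(=O)(=O)c2ccc(C)cc2)C=C2C(C)(C)CCC[C@@]12C)COC(C)=O | intermediate (not isolated)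
18 | methyl (1R,2R,3S,8aS)-1-[(3E)-3-(acetoxymethyl)-5-methoxy-5-oxopent-3-en-1-yl]-3-diazenyl-5,5,8a-trimethyl-1,2,3,5,6,7,8,8a-octahydronaphthalene-2-carboxylate | COC(=O)/C=C(\CC[C@@H]1[C@@H](C(=O)OC)[C@@H](N=N)C=C2C(C)(C)CCC[C@@]12C)COC(C)=O | intermediate (not isolated)
19 | methyl (2E)-3-(acetoxymethyl)-5-[(1R,2S,4aR,8aS)-2-(methoxycarbonyl)-5,5,8a-trimethyl-1,2,4a,5,6,7,8,8a-octahydronaphthalen-1-yl]pent-2-enoate (CNP0190145.1) | COC(=O)/C=C(\CC[C@@H]1[C@@H](C(=O)OC)C=C[C@@H]2C(C)(C)CCC[C@@]12C)COC(C)=O | target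

## Step count and risks

Total: 10 steps. Longest linear sequence: 7 steps (7 → 8 → 9 → 11 → 14 → 15 → 16 → 19, or equally 1 → 3 → 5 → 6 → 14 → 15 → 16 → 19).

**Step 8 (proposed new method).** The copper chelate may not form as drawn because the Boc carbonyl competes for the metal, which would give poor facial selectivity. The tether may also cyclise through the exo (trans-fused) mode, and a slow catalysed reaction would let the racemic thermal background or acid-induced loss of the ene-carbamate take over. The fallback uses known chemistry and sets out from 11 and 6. Cross-metathesis of 11 with commercial 3-acryloyl-1,3-oxazolidin-2-one (Hoveyda–Grubbs II, CH2Cl2, 40 °C) should give 3-[(2E,6E)-6-(acetoxymethyl)-8-methoxy-8-oxoocta-2,6-dienoyl]-1,3-oxazolidin-2-one F1. An intermolecular Diels–Alder reaction of F1 with the 1-hydrazinodiene 6 under [Cu((R,R)-t-Bu-box)](SbF6)2 (two-point imide binding, Cα-Si-face attack, nitrogen-directed "ortho" regiochemistry, imide endo) should give the cyclohexene imide F2. Methanolysis of the imide (Sm(OTf)3 cat., MeOH, 23 °C) returns to the route at 16.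

**Step 2.** Coupling may occur at the terminal NH2 instead of the Boc-bearing nitrogen, and the dienyl iodide or the N-amino ene-carbamate may decompose at 80 °C under basic copper conditions. The fallback sets out from 3. Copper-catalysed vinylation of tert-butyl carbamate (CuI, N,N′-dimethylethylenediamine, K2CO3, toluene, 70 °C) has only one N–H site and should give tert-butyl N-[(E)-2-(2,6,6-trimethylcyclohex-1-en-1-yl)ethenyl]carbamate F3. Electrophilic N-amination of its sodium salt (NaH, then O-(diphenylphosphinyl)hydroxylamine, THF, 0 °C) returns to the route at 5.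

**Step 9.** Methoxide may not discriminate fully between the activated lactam and the allylic acetate, and excess base could epimerise C8 or trigger retro-aza-Michael loss of the hydrazide. The fallback sets out from 15 and gives up the acetate on purpose. K2CO3 (excess) in MeOH at 0 °C should open the lactam and cleave the acetate to give the hydroxy ester F4. Selective O-acetylation of its primary allylic alcohol (Ac2O, pyridine, CH2Cl2, 0 °C, no DMAP) returns to the route at 16.

Further compounds
F1 | step 8 | 3-[(2E,6E)-6-(acetoxymethyl)-8-methoxy-8-oxoocta-2,6-dienoyl]-1,3-oxazolidin-2-one | COC(=O)/C=C(\CC/C=C/C(=O)N1CCOC1=O)COC(C)=O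
F2 | step 8 | methyl (2E)-3-(acetoxymethyl)-5-[(1R,2R,3S,8aS)-3-[1-(tert-butoxycarbonyl)-2-tosylhydrazin-1-yl]-5,5,8a-trimethyl-2-(2-oxo-1,3-oxazolidine-3-carbonyl)-1,2,3,5,6,7,8,8a-octahydronaphthalen-1-yl]pent-2-enoate | COC(=O)/C=C(\CC[C@@H]1[C@@H](C(=O)N2CCOC2=O)[C@@H](N(NS(=O)(=O)c2ccc(C)cc2)C(=O)OC(C)(C)C)C=C2C(C)(C)CCC[C@@]12C)COC(C)=O
F3 | step 2 | tert-butyl N-[(E)-2-(2,6,6-trimethylcyclohex-1-en-1-yl)ethenyl]carbamate | CC1=C(/C=C/NC(=O)OC(C)(C)C)C(C)(C)CCC1
F4 | step 9 | methyl (1R,2R,3S,8aS)-3-[1-(tert-butoxycarbonyl)-2-tosylhydrazin-1-yl]-1-[(3E)-3-(hydroxymethyl)-5-methoxy-5-oxopent-3-en-1-yl]-5,5,8a-trimethyl-1,2,3,5,6,7,8,8a-octahydronaphthalene-2-carboxylate | COC(=O)/C=C(\CC[C@@H]1[C@@H](C(=O)OC)[C@@H](N(NS(=O)(=O)c2ccc(C)cc2)C(=O)OC(C)(C)C)C=C2C(C)(C)CCC[C@@]12C)CO
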